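**Retrosynthetic overview**
- The target comes from its 5,8,3',5'-tetra-O-benzyl ether by global hydrogenolysis. The 3-OH comes from epoxidation of the flavone C2=C3 bond followed by acid opening.
- Ring C is the only ring built. It forms by oxa-Michael closure and dehydrogenation of a 2'-hydroxychalcone; rings A and B are bought as arenes.
- The key C-C bond (later C2-C3) is made by a Claisen-Schmidt aldol condensation of the ring A methyl ketone with the ring B aldehyde.
- The ring A ketone comes from 3,4,5-trimethoxyphenol: methylation, Friedel-Crafts acetylation with ortho-demethylation, an O-allyl mask, oxidative demethylation to the p-quinone, reduction, benzylation and deallylation.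
- The ring B aldehyde comes from methyl gallate: 4-O-methylation, 3,5-di-O-benzylation, then ester to alcohol to aldehyde.

Assumption: the SMILES contains no stereocentre and no stereogenic double bond, so the target is achiral and no enantiocontrol is needed; the stereocentres of transient intermediates 15, 17 and 19 are racemic and are erased.

**Step 1**
Reactants: 1 3,4,5-trimethoxyphenol
Product: 2 1,2,3,5-tetramethoxybenzene
Conditions: MeI, K2CO3, acetone, reflux
Reagents that add atoms: methyl iodide, CI
Why: Williamson ether synthesis on an unhindered phenoxide is high-yielding and gives a symmetric arene whose two free ring positions are equivalent, so the following acylation has no regiochemical choice.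

**Step 2**
Reactants: 2 1,2,3,5-tetramethoxybenzene
Product: 4 2-hydroxy-3,4,6-trimethoxyacetophenone, via 2,3,4,6-tetramethoxyacetophenone 3 (not isolated)
Conditions: AcCl (1.2 equiv), AlCl3 (2.5 equiv), Et2O, 0 °C to rt; then 2 M HCl
Reagents that add atoms: acetyl chloride, CC(=O)Cl
Why: Friedel-Crafts acylation at either equivalent activated position is followed in the same flask by carbonyl-chelated AlCl3 ether cleavage, which takes the 2-methoxy group because it is wedged between the acetyl and the 3-methoxy group, twisted out of plane and therefore the more basic and more strained of the two ortho ethers (checked by NOE from H-5 to two OMe groups in 4).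

**Step 3**
Reactants: 4 2-hydroxy-3,4,6-trimethoxyacetophenone
Product: 5 2-(allyloxy)-3,4,6-trimethoxyacetophenone
Conditions: allyl bromide, K2CO3, DMF, 60 °C
Reagents that add atoms: allyl bromide, C=CCBr
Why: Williamson ether synthesis masks the future O1 oxygen as an allyl ether, which tolerates the oxidant, reductant and base of steps 4 to 6 and can later be removed without touching benzyl ethers, and warm DMF overcomes the hydrogen bond of the chelated phenol.

**Step 4**
Reactants: 5 2-(allyloxy)-3,4,6-trimethoxyacetophenone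
Product: 6 2-acetyl-3-(allyloxy)-5-methoxy-1,4-benzoquinone
Conditions: (NH4)2Ce(NO3)6 (2.3 equiv), MeCN/H2O, 0 °C, 15 min; extractive work-up, used crude
Reagents that add atoms: water, O
Why: Oxidative demethylation by the one-electron oxidant tetravalent cerium turns the only para-related pair of methoxy groups (C3 and C6) into the p-quinone, with water supplying both new carbonyl oxygens, while the 4-methoxy and 2-allyloxy groups have no para oxygen partner and stay.

**Step 5**
Reactants: 6 2-acetyl-3-(allyloxy)-5-methoxy-1,4-benzoquinone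
Product: 7 2-(allyloxy)-3,6-dihydroxy-4-methoxyacetophenone
Conditions: Na2S2O4, EtOAc/H2O, rt
Reagents that add atoms: none
Why: Dithionite reduction of a quinone to its hydroquinone is fast and clean in a two-phase system and touches neither the aryl ketone nor the allyl ether.

**Step 6**
Reactants: 7 2-(allyloxy)-3,6-dihydroxy-4-methoxyacetophenone
Product: 8 2-(allyloxy)-3,6-bis(benzyloxy)-4-methoxyacetophenone
Conditions: BnBr (2.6 equiv), K2CO3, degassed DMF, N2, 65 °C
Reagents that add atoms: benzyl bromide, BrCc1ccccc1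
Why: Double Williamson ether synthesis puts hydrogenolysable benzyl groups on exactly the two oxygens that end as 5-OH and 8-OH, with exclusion of air preventing re-oxidation of the hydroquinone and heating bringing the chelated 6-OH to reaction.

**Step 7**
Reactants: 8 2-(allyloxy)-3,6-bis(benzyloxy)-4-methoxyacetophenone
Product: 9 3,6-bis(benzyloxy)-2-hydroxy-4-methoxyacetophenone
Conditions: Pd(PPh3)4 (5 mol %), morpholine, THF, rt
Reagents that add atoms: none
Why: In this Tsuji-Trost type deallylation zerovalent palladium ionises the allyl aryl ether to a pi-allyl complex and a well-stabilised ortho-acyl phenoxide, morpholine traps the allyl unit, and benzyl and methyl ethers are inert.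

**Step 8**
Reactants: 10 methyl gallate (methyl 3,4,5-trihydroxybenzoate)
Product: 11 methyl 3,5-dihydroxy-4-methoxybenzoate
Conditions: MeI (1.05 equiv), K2CO3 (1.0 equiv), DMF, N2, rt
Reagents that add atoms: methyl iodide, CI
Why: The 4-OH para to the ester is the most acidic phenol of methyl gallate, so one equivalent of base forms mainly the 4-phenoxide and the Williamson alkylation goes there, with minor isomers and dimethyl ethers removed by chromatography or crystallisation.

**Step 9**
Reactants: 11 methyl 3,5-dihydroxy-4-methoxybenzoate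
Product: 12 methyl 3,5-bis(benzyloxy)-4-methoxybenzoate
Conditions: BnBr (2.4 equiv), K2CO3, DMF, 60 °C
Reagents that add atoms: benzyl bromide, BrCc1ccccc1
Why: Exhaustive Williamson benzylation of the two remaining equivalent phenols has no selectivity issue, and the methyl ester survives K2CO3 in DMF.

**Step 10**
Reactants: 12 methyl 3,5-bis(benzyloxy)-4-methoxybenzoate
Product: 13 [3,5-bis(benzyloxy)-4-methoxyphenyl]methanol
Conditions: LiAlH4, THF, 0 °C to rt; aqueous NaOH work-up
Reagents that add atoms: none
Why: Hydride reduction of the ester to the benzylic alcohol is more dependable than a partial reduction to the aldehyde and leaves aryl ethers untouched.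

**Step 11**
Reactants: 13 [3,5-bis(benzyloxy)-4-methoxyphenyl]methanol
Product: 14 3,5-bis(benzyloxy)-4-methoxybenzaldehyde
Conditions: activated MnO2 (10 equiv), CH2Cl2, rt
Reagents that add atoms: none
Why: Activated MnO2 oxidises benzylic alcohols selectively and stops at the aldehyde without over-oxidation.

**Step 12**
Reactants: 9 3,6-bis(benzyloxy)-2-hydroxy-4-methoxyacetophenone; 14 3,5-bis(benzyloxy)-4-methoxybenzaldehyde
Product: 16 (E)-1-[3,6-bis(benzyloxy)-2-hydroxy-4-methoxyphenyl]-3-[3,5-bis(benzyloxy)-4-methoxyphenyl]prop-2-en-1-one, via aldol adduct 15 (not isolated)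
Conditions: KOH (50% aq), EtOH/THF, rt, 24-48 h; then dilute HCl
Reagents that add atoms: none
Why: In this Claisen-Schmidt (crossed aldol) condensation only 9 can form an enolate and 14 is a non-enolisable aldehyde, so a single cross product forms, and E1cB loss of water from racemic aldol 15 under thermodynamic control gives the (E)-enone with no stereocentre left.

**Step 13**
Reactants: 16 (E)-chalcone from step 12
Product: 18 5,8-bis(benzyloxy)-2-[3,5-bis(benzyloxy)-4-methoxyphenyl]-7-methoxy-4H-chromen-4-one, via flavanone 17 (not isolated)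
Conditions: I2 (10 mol %), DMSO, 130 °C; aq Na2S2O3 work-up
Reagents that add atoms: none
Why: Intramolecular oxa-Michael addition of the 2'-OH, the only free phenol, closes ring C to racemic flavanone 17, and iodine-mediated dehydrogenation with DMSO as terminal oxidant converts it to the flavone, erasing the C2 stereocentre.

**Step 14**
Reactants: 18 tetra-O-benzyl flavone from step 13
Product: 20 5,8-bis(benzyloxy)-2-[3,5-bis(benzyloxy)-4-methoxyphenyl]-3-hydroxy-7-methoxy-4H-chromen-4-one, via 2,3-epoxide 19 (not isolated)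
Conditions: dimethyldioxirane (acetone solution, 2-3 equiv), CH2Cl2, 0 °C; then p-TsOH (cat.), CH2Cl2, rt
Reagents that add atoms: dimethyldioxirane, CC1(C)OO1
Why: Electrophilic epoxidation of the enol-ether-like C2=C3 bond gives racemic epoxide 19, which under acid catalysis opens at the benzylic acetal carbon C2 and loses the C3 proton to give the achiral 3-hydroxyflavone under metal-free conditions that spare benzyl ethers at low temperature.

**Step 15**
Reactants: 20 tetra-O-benzyl flavonol from step 14
Product: 21 2-(3,5-dihydroxy-4-methoxyphenyl)-3,5,8-trihydroxy-7-methoxy-4H-chromen-4-one (target)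
Conditions: H2 (1 atm), 10% Pd/C, THF/MeOH, rt; filtration and concentration under Ar
Reagents that add atoms: none
Why: Catalytic hydrogenolysis cleaves all four benzyl aryl ethers under neutral conditions while the methyl ethers and the vinylogous-ester C2=C3 bond of the flavonol are inert, and air-free handling protects the oxidation-prone 5,8-hydroquinone.

**Compound list**
1 | 3,4,5-trimethoxyphenol | COc1cc(O)cc(OC)c1OC | starting material
2 | 1,2,3,5-tetramethoxybenzene | COc1cc(OC)c(OC)c(OC)c1 | intermediate
3 | 2,3,4,6-tetramethoxyacetophenone | CC(=O)c1c(OC)cc(OC)c(OC)c1OC | intermediate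
4 | 2-hydroxy-3,4,6-trimethoxyacetophenone | CC(=O)c1c(OC)cc(OC)c(OC)c1O | intermediate
5 | 2-(allyloxy)-3,4,6-trimethoxyacetophenone | CC(=O)c1c(OC)cc(OC)c(OC)c1OCC=C | intermediate
6 | 2-acetyl-3-(allyloxy)-5-methoxy-1,4-benzoquinone | CC(=O)C1=C(OCC=C)C(=O)C(OC)=CC1=O | intermediate
7 | 2-(allyloxy)-3,6-dihydroxy-4-methoxyacetophenone | CC(=O)c1c(O)cc(OC)c(O)c1OCC=C | intermediate
8 | 2-(allyloxy)-3,6-bis(benzyloxy)-4-methoxyacetophenone | CC(=O)c1c(OCc2ccccc2)cc(OC)c(OCc2ccccc2)c1OCC=C | intermediate
9 | 3,6-bis(benzyloxy)-2-hydroxy-4-methoxyacetophenone | CC(=O)c1c(OCc2ccccc2)cc(OC)c(OCc2ccccc2)c1O | intermediate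
10 | methyl gallate | COC(=O)c1cc(O)c(O)c(O)c1 | starting material
11 | methyl 3,5-dihydroxy-4-methoxybenzoate | COC(=O)c1cc(O)c(OC)c(O)c1 | intermediate
12 | methyl 3,5-bis(benzyloxy)-4-methoxybenzoate | COC(=O)c1cc(OCc2ccccc2)c(OC)c(OCc2ccccc2)c1 | intermediate
13 | [3,5-bis(benzyloxy)-4-methoxyphenyl]methanol | OCc1cc(OCc2ccccc2)c(OC)c(OCc2ccccc2)c1 | intermediate
14 | 3,5-bis(benzyloxy)-4-methoxybenzaldehyde | O=Cc1cc(OCc2ccccc2)c(OC)c(OCc2ccccc2)c1 | intermediate
15 | racemic aldol adduct, 1-[3,6-bis(benzyloxy)-2-hydroxy-4-methoxyphenyl]-3-[3,5-bis(benzyloxy)-4-methoxyphenyl]-3-hydroxypropan-1-one | O=C(CC(O)c1cc(OCc2ccccc2)c(OC)c(OCc2ccccc2)c1)c1c(O)c(OCc2ccccc2)c(OC)cc1OCc1ccccc1 | intermediate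
16 | (E)-1-[3,6-bis(benzyloxy)-2-hydroxy-4-methoxyphenyl]-3-[3,5-bis(benzyloxy)-4-methoxyphenyl]prop-2-en-1-one | O=C(/C=C/c1cc(OCc2ccccc2)c(OC)c(OCc2ccccc2)c1)c1c(O)c(OCc2ccccc2)c(OC)cc1OCc1ccccc1 | intermediate
17 | racemic flavanone, 5,8-bis(benzyloxy)-2-[3,5-bis(benzyloxy)-4-methoxyphenyl]-7-methoxychroman-4-one | O=C1CC(c2cc(OCc3ccccc3)c(OC)c(OCc3ccccc3)c2)Oc2c1c(OCc1ccccc1)cc(OC)c2OCc1ccccc1 | intermediate
18 | 5,8-bis(benzyloxy)-2-[3,5-bis(benzyloxy)-4-methoxyphenyl]-7-methoxy-4H-chromen-4-one | O=c1cc(-c2cc(OCc3ccccc3)c(OC)c(OCc3ccccc3)c2)oc2c1c(OCc1ccccc1)cc(OC)c2OCc1ccccc1 | intermediate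
19 | racemic 2,3-epoxide of 18 (oxirane fused across C2-C3 of ring C) | O=C1C2OC2(c2cc(OCc3ccccc3)c(OC)c(OCc3ccccc3)c2)Oc2c1c(OCc1ccccc1)cc(OC)c2OCc1ccccc1 | intermediate
20 | 5,8-bis(benzyloxy)-2-[3,5-bis(benzyloxy)-4-methoxyphenyl]-3-hydroxy-7-methoxy-4H-chromen-4-one | O=c1c(O)c(-c2cc(OCc3ccccc3)c(OC)c(OCc3ccccc3)c2)oc2c1c(OCc1ccccc1)cc(OC)c2OCc1ccccc1 | intermediate
21 | 2-(3,5-dihydroxy-4-methoxyphenyl)-3,5,8-trihydroxy-7-methoxy-4H-chromen-4-one | COc1cc(O)c2c(=O)c(O)c(-c3cc(O)c(OC)c(O)c3)oc2c1O | target

**Totals**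
- Total step count: 15.
- Longest linear sequence: 11 steps (steps 1-7, then 12-15).

**Three steps most likely to fail**

*Step 4.* Quinone 6 carries its allyloxy group on a carbon activated by two carbonyl groups, so hydrolysis or decomposition in the acidic aqueous oxidant is the main danger.
- The fallback moves the oxidation behind ring closure. There ring C itself masks the O1 oxygen, so no allyl group and no acylquinone are needed.
- It sets out from 4 (together with 14) and comes back at 18.
- Claisen-Schmidt condensation of 4 with 14 (KOH, EtOH) gives (E)-3-[3,5-bis(benzyloxy)-4-methoxyphenyl]-1-(2-hydroxy-3,4,6-trimethoxyphenyl)prop-2-en-1-one F1.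
- I2 in hot DMSO closes this to 2-[3,5-bis(benzyloxy)-4-methoxyphenyl]-5,7,8-trimethoxy-4H-chromen-4-one F2.
- (NH4)2Ce(NO3)6 in MeCN/H2O removes the para-related 5- and 8-methyl groups to give 2-[3,5-bis(benzyloxy)-4-methoxyphenyl]-7-methoxy-4H-chromene-4,5,8-trione F3.
- Na2S2O4 reduces it to 2-[3,5-bis(benzyloxy)-4-methoxyphenyl]-5,8-dihydroxy-7-methoxy-4H-chromen-4-one F4.
- BnBr/K2CO3 in degassed DMF then gives 18.

*Step 14.* Dimethyldioxirane may attack the very electron-rich ring A or the benzylic C-H bonds before the C2=C3 bond is consumed.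
- The fallback replaces electrophilic epoxidation by a C3 carbanion route. It sets out from 18 and comes back at 20.
- Lithium diisopropylamide in THF at -78 °C deprotonates C3 to give the 3-lithioflavone F5.
- B(OMe)3 traps it as dimethyl {5,8-bis(benzyloxy)-2-[3,5-bis(benzyloxy)-4-methoxyphenyl]-7-methoxy-4-oxo-4H-chromen-3-yl}boronate F6.
- H2O2/AcOH oxidises the C-B bond to the C3-OH of 20.

*Step 8.* The acidity difference between the phenols gives only moderate selectivity, and the gallate anion is air-sensitive.
- The fallback replaces direct alkylation by full protection followed by selective unmasking. It sets out from 10 and comes back at 11.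
- Ac2O/pyridine gives methyl 3,4,5-triacetoxybenzoate F7.
- MeI/K2CO3 in refluxing acetone cleaves only the 4-acetate, whose phenoxide is the best leaving group because it is para to the ester. The phenoxide is methylated in situ to give methyl 3,5-diacetoxy-4-methoxybenzoate F8.
- K2CO3 in MeOH removes the two remaining acetates to give 11.

**Further compounds**
F1 | step 4 | (E)-3-[3,5-bis(benzyloxy)-4-methoxyphenyl]-1-(2-hydroxy-3,4,6-trimethoxyphenyl)prop-2-en-1-one | O=C(/C=C/c1cc(OCc2ccccc2)c(OC)c(OCc2ccccc2)c1)c1c(O)c(OC)c(OC)cc1OC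
F2 | step 4 | 2-[3,5-bis(benzyloxy)-4-methoxyphenyl]-5,7,8-trimethoxy-4H-chromen-4-one | O=c1cc(-c2cc(OCc3ccccc3)c(OC)c(OCc3ccccc3)c2)oc2c1c(OC)cc(OC)c2OC
F3 | step 4 | 2-[3,5-bis(benzyloxy)-4-methoxyphenyl]-7-methoxy-4H-chromene-4,5,8-trione | COC1=CC(=O)C2=C(OC(=CC2=O)c2cc(OCc3ccccc3)c(OC)c(OCc3ccccc3)c2)C1=O
F4 | step 4 | 2-[3,5-bis(benzyloxy)-4-methoxyphenyl]-5,8-dihydroxy-7-methoxy-4H-chromen-4-one | O=c1cc(-c2cc(OCc3ccccc3)c(OC)c(OCc3ccccc3)c2)oc2c1c(O)cc(OC)c2O
F5 | step 14 | 3-lithioflavone (C3-lithiated 18) | [Li]c1c(-c2cc(OCc3ccccc3)c(OC)c(OCc3ccccc3)c2)oc2c(c1=O)c(OCc1ccccc1)cc(OC)c2OCc1ccccc1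
F6 | step 14 | dimethyl {5,8-bis(benzyloxy)-2-[3,5-bis(benzyloxy)-4-methoxyphenyl]-7-methoxy-4-oxo-4H-chromen-3-yl}boronate | COB(OC)c1c(-c2cc(OCc3ccccc3)c(OC)c(OCc3ccccc3)c2)oc2c(c1=O)c(OCc1ccccc1)cc(OC)c2OCc1ccccc1
F7 | step 8 | methyl 3,4,5-triacetoxybenzoate | COC(=O)c1cc(OC(C)=O)c(OC(C)=O)c(OC(C)=O)c1
F8 | step 8 | methyl 3,5-diacetoxy-4-methoxybenzoate | COC(=O)c1cc(OC(C)=O)c(OC)c(OC(C)=O)c1
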